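I started from four neighbouring flasks with one charge; they differed in what went in when, and how hot.

    2 starting material → side product (k1 = 0.53 /M/s, Ea1 = 78.0 kJ/mol)
    crystals ⇌ target, rate k2*(cs2 - [target]) while solid is left; crystals form when [target] > cs2 (cs2 = 2.4 mM, k2 = 2.2 /s)
    starting material + reagent → target (k3 = 0.78 /M/s, Ea3 = 47.0 kJ/mol)
    target ⇌ isomer of the product (K4 = 1.0, k4 = 0.0049 /s, Ea4 = 104 kJ/mol, ΔH4 = −32.0 kJ/mol)
    (constants at 110 °C)

all flasks: time 2.5 min

| flask | starting material | reagent | temperature | remark |
|---|---|---|---|---|
| north-east | 0.017 M (fed, over 2.0 min) | 1.10 equiv | 110 °C | all else is in the flask from the start; the feed brings no volume worth counting |
| north-west | 0.017 M | 1.10 equiv (fed, over 2.0 min) |  | the addition at 70 °C, then warmed to 110 °C; the feed brings no volume worth counting |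
| south-west | 0.017 M | 1.10 equiv (fed, over 12 s) | 110 °C | all else is in the flask from the start; the feed brings no volume worth counting |
| north | 0.017 M | 1.10 equiv | 110 °C | everything together at the start |

- percent here means starting material units held: one side product counts as two
- what is said of target includes crystals
- a step written with two of one species runs at k times the square of its concentration and takes two of it each time
- crystals is a solid; its amount is given per volume of the solution
- all constants are for 110 °C and move with temperature by the activation energies and enthalpies

* the flask that comes out highest in amount of target, in percent of the starting material charged, or "all alike" when all lie within 1.5 percentage points (north-east / north-west / south-west / north / all alike)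
* target at the end, in percent of the starting material charged, north-east
* target at the end, in percent of the starting material charged, north-west
* target at the end, in percent of the starting material charged, south-west
* target at the end, in percent of the starting material charged, north

Starting material had two exits, so I folded the givens into one number. North began at 0.809. That is S, the rate of starting material into target over its rate into side product, a selectivity factor. The concentration cancelled at the charge. S of one is the even split, and north began below it. The share going to target is S over one plus S, here 44.7%.

I committed to about 44.7% for north. Starting material fell by both exits and reagent by one, with reagent in excess, so I expected S to climb. Against that stood lost time and the isomer. The half-life of starting material by the target step, as charged, was 0.79 min.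

Feeding starting material raised S, but in north-east the last of it arrived with 0.500 min to go, less than that half-life. South-west began with S at zero, but for a short while. North-west had the same short tail as north-east, after a cold addition. I put north on top, by little, and north-west last.

The forecast gave 42.3% for north-east, 31.3% for north-west, 41% for south-west and 43.7% for north, with north highest, holding that “time at full rate matters more than the selectivity gained by slow feeding”. My north figure stood above its value.

The flasks gave 41.9% in north-east, 29.8% in north-west, 40.7% in south-west and 43.7% in north, so north came highest and the forecast held. North-east ended with 26.8% starting material and 25.4% side product, north with 10.0% and 39.0%. In north, target and isomer together took 56.6% of what had reacted, and the isomer held 7.19%. My figure was a share at the start and this one covers the whole run, so the nearness of my figure to north's result was no check.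

For a flask like north-west but with 4.40 equiv of reagent, S on the whole reagent charge at 110 °C came to 3.24, above the even split, with a share of 76.4%. That flask's reagent was fed at 70 °C, so its S began at zero, and this figure gave a direction, not the flask's share. That flask gave 75.9% target, with 9.99% starting material left, and target and isomer together took 86.7% of what had reacted.

(Its constants belong to no real substance; the result is computed.)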